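**Strategy.** The middle unit is not made as a flavan but as a flat 3‑benzyloxy‑4‑aryl‑flavylium ion. Its C4 carries C8 of the epicatechin unit (added as an aryllithium to a flavone carbonyl) and its C8 already carries C4 of the upper epirobinetinidol unit. One operation then dearomatises the benzopyrylium ring: chiral‑phosphate‑paired hydride transfer followed by ionic hydrogenation delivers three hydrogens to one face of the O1–C2–C3–C4 pyran ring. This sets the all‑cis C2/C3/C4 triad, which a C4‑cation coupling cannot give. The precursor is an achiral flavonol core flanked by the two chiral units.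

Key step: step 17

**Remarks.**
- Assumption on the structure: the SMILES is read as epirobinetinidol‑(4β→8)‑epirobinetinidol‑(4α→8)‑epicatechin. Upper unit 2R,3R,4R (2,3‑cis‑3,4‑trans), middle unit 2R,3R,4S (all‑cis), lower unit 2R,3R.
- Assumption on the catalyst: (R)‑TRIP is written as the matched enantiomer; a test run decides between (R) and (S).
- Commercial materials: 1, 9, 14, 18, both TRIP enantiomers and the Hantzsch ester.
- Abbreviations in names: U = (2R,3R,4R)‑3,7‑bis(benzyloxy)‑2‑[3,4,5‑tris(benzyloxy)phenyl]chroman‑4‑yl (aryl bond trans to the 3‑benzyloxy group). Lw = (2R,3R)‑3,5,7‑tris(benzyloxy)‑2‑[3,4‑bis(benzyloxy)phenyl]chroman‑8‑yl.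

## Route

Step 1
Reactants: 1 (+)-dihydrorobinetin
Product: 2 (2R,3R)-7,3',4',5'-tetra-O-benzyldihydrorobinetin
Conditions: BnBr (4.4 equiv), K2CO3, DMF, rt, Ar
Reagents that add atoms: benzyl bromide BrCc1ccccc1
Why: Williamson etherification in which carbonate deprotonates only the four phenols, so the secondary 3‑OH stays free and C2/C3 are not touched.

Step 2
Reactants: 2 tetra-O-benzyldihydrorobinetin
Product: 4 (2R,3S)-7,3',4',5'-tetra-O-benzylrobinetinidol, via flavan-3,4-diol 3 (not isolated)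
Conditions: NaBH4, THF/MeOH, 0 °C; then Et3SiH, TFA, CH2Cl2, −20 °C
Reagents that add atoms: none
Why: Borohydride reduction of the aryl ketone and ionic hydrogenation of the resulting 2,4‑dialkoxybenzylic alcohol delete the C4 oxygen (the usual dihydroflavonol‑to‑flavan‑3‑ol conversion), with excess silane trapping the cation before any hydride shift and C2/C3 retained.

Step 3
Reactants: 4 tetra-O-benzylrobinetinidol
Product: 5 (2R)-7-(benzyloxy)-2-[3,4,5-tris(benzyloxy)phenyl]chroman-3-one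
Conditions: Dess–Martin periodinane, NaHCO3, CH2Cl2, rt
Reagents that add atoms: none
Why: Dess–Martin oxidation under near‑neutral conditions should give the flavan‑3‑one without epimerising the adjacent C2 centre.

Step 4
Reactants: 5 flavan-3-one
Product: 6 (2R,3R)-7,3',4',5'-tetra-O-benzylepirobinetinidol
Conditions: L-Selectride, LiBr, THF, −78 °C
Reagents that add atoms: none
Why: Bulky‑hydride reduction in which hydride enters the 3‑ketone from the face opposite the C2 aryl group and gives the axial 3‑alcohol, i.e. the 2,3‑cis (3R) series, as in the standard catechin‑to‑epicatechin inversion.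

Step 5
Reactants: 6 tetra-O-benzylepirobinetinidol
Product: 7 (2R,3R)-3,7,3',4',5'-penta-O-benzylepirobinetinidol
Conditions: NaH, BnBr, Bu4NI (cat.), DMF, 0 °C → rt
Reagents that add atoms: benzyl bromide BrCc1ccccc1
Why: Williamson etherification of the secondary alkoxide masks the 3‑OH for the later organolithium step.

Step 6
Reactants: 7 penta-O-benzylepirobinetinidol
Product: 8 4β-(2-ethoxyethoxy)-3,7,3',4',5'-penta-O-benzylepirobinetinidol
Conditions: DDQ (2 equiv), 2-ethoxyethanol, CH2Cl2, rt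
Reagents that add atoms: 2-ethoxyethanol CCOCCO
Why: DDQ benzylic oxidation in which hydride abstraction from the 2,4‑dialkoxybenzylic C4–H gives a cation that the alcohol captures trans to the 3‑benzyloxy group (4β), the standard C4 activation of benzylated flavan‑3‑ols.

Step 7
Reactants: 9 2,4,6-trihydroxyacetophenone
Product: 10 1-[4-(benzyloxy)-2,6-dihydroxyphenyl]ethanone
Conditions: BnBr (1.0 equiv), K2CO3, acetone, rt
Reagents that add atoms: benzyl bromide BrCc1ccccc1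
Why: Williamson etherification of the para hydroxyl, the only one not hydrogen‑bonded to the acetyl group, keeps the ring symmetric so that its two free carbons remain equivalent.

Step 8
Reactants: 8 4β-(2-ethoxyethoxy) ether; 10 1-[4-(benzyloxy)-2,6-dihydroxyphenyl]ethanone (3 equiv)
Product: 11 1-[4-(benzyloxy)-2,6-dihydroxy-3-U-phenyl]ethanone
Conditions: BF3·OEt2, CH2Cl2, −40 → 0 °C
Reagents that add atoms: none
Why: Lewis‑acid Friedel–Crafts coupling of the flavan‑4‑yl cation with the acylphloroglucinol, in which either of the two equivalent ring carbons attacks C4 anti to the 3‑benzyloxy group, fixing both the 3,4‑trans (4R) centre and the attachment at a carbon flanked by two oxygens.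

Step 9
Reactants: 11 coupled dihydroxy ketone
Product: 12 2-acetyl-5-(benzyloxy)-3-hydroxy-4-U-phenyl trifluoromethanesulfonate
Conditions: PhNTf2 (1.05 equiv), Et3N, DMAP (cat.), CH2Cl2, 0 °C
Reagents that add atoms: N-phenylbis(trifluoromethanesulfonimide) O=S(=O)(N(c1ccccc1)S(=O)(=O)C(F)(F)F)C(F)(F)F
Why: Site‑selective O‑sulfonylation, since the 6‑OH is open whereas the 2‑OH is buried between the acetyl group and the flavanyl substituent, so only the former should be triflated.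

Step 10
Reactants: 12 aryl triflate
Product: 13 1-[4-(benzyloxy)-2-hydroxy-3-U-phenyl]ethanone
Conditions: Pd(OAc)2 (5 mol %), dppf, HCO2H, Et3N, DMF, 70 °C
Reagents that add atoms: none
Why: Palladium‑catalysed formate reduction of the aryl triflate (oxidative addition, formate decarboxylation, reductive elimination) removes the surplus oxygen and leaves benzyl ethers untouched.

Step 11
Reactants: 13 hydroxy ketone; 14 3,4,5-tris(benzyloxy)benzaldehyde
Product: 16 7-(benzyloxy)-3-hydroxy-8-U-2-[3,4,5-tris(benzyloxy)phenyl]-4H-chromen-4-one, via chalcone 15 (not isolated)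
Conditions: KOH, EtOH/THF, rt; then 30 % H2O2, 0 °C → rt
Reagents that add atoms: hydrogen peroxide OO
Why: Claisen–Schmidt condensation followed by Algar–Flynn–Oyamada oxidative cyclisation through the single free phenol builds the flat 3‑hydroxyflavone ring (a chalcone lacking a 6'‑substituent gives the flavonol, not the aurone), and no stereocentre is formed.

Step 12
Reactants: 16 flavonol
Product: 17 3,7-bis(benzyloxy)-8-U-2-[3,4,5-tris(benzyloxy)phenyl]-4H-chromen-4-one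
Conditions: BnBr, K2CO3, DMF, 50 °C
Reagents that add atoms: benzyl bromide BrCc1ccccc1
Why: Williamson etherification of the acidic flavonol 3‑OH.

Step 13
Reactants: 18 (−)-epicatechin
Product: 19 5,7,3',4'-tetra-O-benzylepicatechin
Conditions: BnBr (4.4 equiv), K2CO3, DMF, rt, Ar
Reagents that add atoms: benzyl bromide BrCc1ccccc1
Why: Williamson etherification of the four phenols only.

Step 14
Reactants: 19 tetra-O-benzylepicatechin
Product: 20 8-bromo-5,7,3',4'-tetra-O-benzylepicatechin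
Conditions: NBS (1.0 equiv), CH2Cl2, −78 °C → rt
Reagents that add atoms: N-bromosuccinimide O=C1CCC(=O)N1Br
Why: Electrophilic aromatic bromination at C8, the less hindered of the two free phloroglucinol‑type positions of this ether.

Step 15
Reactants: 20 8-bromo tetrabenzyl ether
Product: 21 8-bromo-3,5,7,3',4'-penta-O-benzylepicatechin
Conditions: NaH, BnBr, DMF, 0 °C → rt
Reagents that add atoms: benzyl bromide BrCc1ccccc1
Why: Williamson etherification of the 3‑alkoxide.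

Step 16
Reactants: 21 8-bromo-penta-O-benzylepicatechin; 17 flavone
Product: 23 3,7-bis(benzyloxy)-4-Lw-8-U-2-[3,4,5-tris(benzyloxy)phenyl]-4H-chromen-4-ol, via aryllithium 22 (not isolated)
Conditions: tBuLi (2 equiv), THF, −78 °C; then 17, −78 → −30 °C; aq. NaHCO3; used crude
Reagents that add atoms: none
Why: Bromine–lithium exchange and 1,2‑addition of the aryllithium to the chromone carbonyl, the classical organometallic entry to 4‑substituted flavylium precursors, in which the carbinol centre C4 forms without control because it is ionised in step 17.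

Step 17
Reactants: 23 chromen-4-ol
Product: 26 pentadeca-O-benzyl ether of the target, via flavylium ion pair 24 (not isolated), via 2H-chromene 25 (not isolated)
Conditions: (R)-TRIP (10 mol %), Hantzsch ester (1.2 equiv), 4 Å MS, toluene, 0 °C → rt; then nBu3SnH (3 equiv), TFA (5 equiv), CH2Cl2, −40 → 0 °C
Reagents that add atoms: none
Why: Proposed new method: the chiral phosphoric acid ionises 23 to the flat benzopyrylium, held as a contact ion pair with the chiral phosphate (24), and the Hantzsch ester transfers hydride to C2 (C4 is screened on both faces by the orthogonal 2,6‑dioxygenated aryl ring), which dearomatises the pyrylium ring without closing any ring and gives 25; the closest known reaction type is the chiral‑phosphate‑paired transfer hydrogenation of 2,4‑diarylbenzopyrylium ions with Hantzsch esters, joined here to the tin hydride/TFA ionic hydrogenation known for 4‑aryl‑flavan‑4‑yl cations. C2 (R) is set by the chiral anion, which must override the weak bias of the two remote units. TFA then protonates the enol ether at C3 on the face opposite the pseudoaxial C2 aryl group (sets C3), and nBu3SnH quenches the resulting C4 benzylic cation opposite the now axial 3‑benzyloxy group (sets C4), so all three hydrogens enter from one face and the 2,3‑cis‑3,4‑cis ring should result. The step needs face selectivity at C2 (catalyst), tolerance to the site of the first hydride (C2 or C4 attack converge on the same all‑cis ring because the later additions are anti to the first‑formed centre) and suppression of hydride exchange between molecules of 25 (excess of the much better tin hydride donor at low temperature).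

Step 18
Reactants: 26 pentadeca-O-benzyl trimer
Product: 27 epirobinetinidol-(4β→8)-epirobinetinidol-(4α→8)-epicatechin (CNP0115797.2)
Conditions: H2 (1 atm), 20 % Pd(OH)2/C, THF/MeOH, rt
Reagents that add atoms: none
Why: Catalytic hydrogenolysis cleaves the fifteen benzyl ethers under neutral conditions that should leave the interflavan C–C bonds and all stereocentres untouched.

## Compound list

1 | (+)-dihydrorobinetin, (2R,3R)-3,7,3',4',5'-pentahydroxyflavanone | Oc1ccc2c(c1)O[C@H](c1cc(O)c(O)c(O)c1)[C@@H](O)C2=O | starting material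

2 | (2R,3R)-7,3',4',5'-tetra-O-benzyldihydrorobinetin | C(c9ccccc9)Oc1ccc2c(c1)O[C@H](c1cc(OCc9ccccc9)c(OCc9ccccc9)c(OCc9ccccc9)c1)[C@@H](O)C2=O | intermediate

3 | (2R,3S)-7-(benzyloxy)-2-[3,4,5-tris(benzyloxy)phenyl]chroman-3,4-diol (2,3-trans, both C4 epimers) | C(c9ccccc9)Oc1ccc2c(c1)O[C@H](c1cc(OCc9ccccc9)c(OCc9ccccc9)c(OCc9ccccc9)c1)[C@@H](O)C2O | intermediate (not isolated)

4 | (2R,3S)-7,3',4',5'-tetra-O-benzylrobinetinidol (2,3-trans) | C(c9ccccc9)Oc1ccc2c(c1)O[C@H](c1cc(OCc9ccccc9)c(OCc9ccccc9)c(OCc9ccccc9)c1)[C@@H](O)C2 | intermediate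

5 | (2R)-7-(benzyloxy)-2-[3,4,5-tris(benzyloxy)phenyl]chroman-3-one | C(c9ccccc9)Oc1ccc2c(c1)O[C@H](c1cc(OCc9ccccc9)c(OCc9ccccc9)c(OCc9ccccc9)c1)C(=O)C2 | intermediate

6 | (2R,3R)-7,3',4',5'-tetra-O-benzylepirobinetinidol (2,3-cis) | C(c9ccccc9)Oc1ccc2c(c1)O[C@H](c1cc(OCc9ccccc9)c(OCc9ccccc9)c(OCc9ccccc9)c1)[C@H](O)C2 | intermediate

7 | (2R,3R)-3,7,3',4',5'-penta-O-benzylepirobinetinidol | C(c9ccccc9)Oc1ccc2c(c1)O[C@H](c1cc(OCc9ccccc9)c(OCc9ccccc9)c(OCc9ccccc9)c1)[C@H](OCc9ccccc9)C2 | intermediate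

8 | 4β-(2-ethoxyethoxy)-3,7,3',4',5'-penta-O-benzylepirobinetinidol (2,3-cis-3,4-trans) | C(c9ccccc9)Oc1ccc2c(c1)O[C@H](c1cc(OCc9ccccc9)c(OCc9ccccc9)c(OCc9ccccc9)c1)[C@H](OCc9ccccc9)[C@H]2OCCOCC | intermediate

9 | 2,4,6-trihydroxyacetophenone | CC(=O)c1c(O)cc(O)cc1O | starting material

10 | 1-[4-(benzyloxy)-2,6-dihydroxyphenyl]ethanone | CC(=O)c1c(O)cc(OCc2ccccc2)cc1O | intermediate

11 | 1-[4-(benzyloxy)-2,6-dihydroxy-3-U-phenyl]ethanone | C(c9ccccc9)Oc1ccc2c(c1)O[C@H](c1cc(OCc9ccccc9)c(OCc9ccccc9)c(OCc9ccccc9)c1)[C@H](OCc9ccccc9)[C@H]2c1c(O)c(C(C)=O)c(O)cc1OCc9ccccc9 | intermediate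

12 | 2-acetyl-5-(benzyloxy)-3-hydroxy-4-U-phenyl trifluoromethanesulfonate | C(c9ccccc9)Oc1ccc2c(c1)O[C@H](c1cc(OCc9ccccc9)c(OCc9ccccc9)c(OCc9ccccc9)c1)[C@H](OCc9ccccc9)[C@H]2c1c(O)c(C(C)=O)c(OS(=O)(=O)C(F)(F)F)cc1OCc9ccccc9 | intermediate

13 | 1-[4-(benzyloxy)-2-hydroxy-3-U-phenyl]ethanone | C(c9ccccc9)Oc1ccc2c(c1)O[C@H](c1cc(OCc9ccccc9)c(OCc9ccccc9)c(OCc9ccccc9)c1)[C@H](OCc9ccccc9)[C@H]2c1c(O)c(C(C)=O)ccc1OCc9ccccc9 | intermediate

14 | 3,4,5-tris(benzyloxy)benzaldehyde | O=Cc1cc(OCc2ccccc2)c(OCc2ccccc2)c(OCc2ccccc2)c1 | starting material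

15 | (E)-1-[4-(benzyloxy)-2-hydroxy-3-U-phenyl]-3-[3,4,5-tris(benzyloxy)phenyl]prop-2-en-1-one | C(c9ccccc9)Oc1ccc2c(c1)O[C@H](c1cc(OCc9ccccc9)c(OCc9ccccc9)c(OCc9ccccc9)c1)[C@H](OCc9ccccc9)[C@H]2c1c(O)c(C(=O)/C=C/c3cc(OCc9ccccc9)c(OCc9ccccc9)c(OCc9ccccc9)c3)ccc1OCc9ccccc9 | intermediate (not isolated)

16 | 7-(benzyloxy)-3-hydroxy-8-U-2-[3,4,5-tris(benzyloxy)phenyl]-4H-chromen-4-one | C(c9ccccc9)Oc1ccc2c(c1)O[C@H](c1cc(OCc9ccccc9)c(OCc9ccccc9)c(OCc9ccccc9)c1)[C@H](OCc9ccccc9)[C@H]2c1c(OCc9ccccc9)ccc2c1oc(-c1cc(OCc9ccccc9)c(OCc9ccccc9)c(OCc9ccccc9)c1)c(O)c2=O | intermediate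

17 | 3,7-bis(benzyloxy)-8-U-2-[3,4,5-tris(benzyloxy)phenyl]-4H-chromen-4-one | C(c9ccccc9)Oc1ccc2c(c1)O[C@H](c1cc(OCc9ccccc9)c(OCc9ccccc9)c(OCc9ccccc9)c1)[C@H](OCc9ccccc9)[C@H]2c1c(OCc9ccccc9)ccc2c1oc(-c1cc(OCc9ccccc9)c(OCc9ccccc9)c(OCc9ccccc9)c1)c(OCc9ccccc9)c2=O | intermediate

18 | (−)-epicatechin, (2R,3R) | Oc1cc(O)c2c(c1)O[C@H](c1ccc(O)c(O)c1)[C@H](O)C2 | starting material

19 | 5,7,3',4'-tetra-O-benzylepicatechin | C(c9ccccc9)Oc1cc(OCc9ccccc9)c2c(c1)O[C@H](c1ccc(OCc9ccccc9)c(OCc9ccccc9)c1)[C@H](O)C2 | intermediate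

20 | 8-bromo-5,7,3',4'-tetra-O-benzylepicatechin | Brc1c(OCc9ccccc9)cc(OCc9ccccc9)c2c1O[C@H](c1ccc(OCc9ccccc9)c(OCc9ccccc9)c1)[C@H](O)C2 | intermediate

21 | 8-bromo-3,5,7,3',4'-penta-O-benzylepicatechin | Brc1c(OCc9ccccc9)cc(OCc9ccccc9)c2c1O[C@H](c1ccc(OCc9ccccc9)c(OCc9ccccc9)c1)[C@H](OCc9ccccc9)C2 | intermediate

22 | 8-lithio-3,5,7,3',4'-penta-O-benzylepicatechin | [Li]c1c(OCc9ccccc9)cc(OCc9ccccc9)c2c1O[C@H](c1ccc(OCc9ccccc9)c(OCc9ccccc9)c1)[C@H](OCc9ccccc9)C2 | intermediate (not isolated)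

23 | 3,7-bis(benzyloxy)-4-Lw-8-U-2-[3,4,5-tris(benzyloxy)phenyl]-4H-chromen-4-ol (both C4 epimers) | C(c9ccccc9)Oc1ccc2c(c1)O[C@H](c1cc(OCc9ccccc9)c(OCc9ccccc9)c(OCc9ccccc9)c1)[C@H](OCc9ccccc9)[C@H]2c1c(OCc9ccccc9)ccc2c1OC(c1cc(OCc9ccccc9)c(OCc9ccccc9)c(OCc9ccccc9)c1)=C(OCc9ccccc9)C2(O)c1c(OCc9ccccc9)cc(OCc9ccccc9)c2c1O[C@H](c1ccc(OCc9ccccc9)c(OCc9ccccc9)c1)[C@H](OCc9ccccc9)C2 | intermediate

24 | 3,7-bis(benzyloxy)-4-Lw-8-U-2-[3,4,5-tris(benzyloxy)phenyl]chromenylium (R)-TRIP phosphate (ion pair; the axial configuration of the anion is not expressed in the SMILES) | C(c9ccccc9)Oc1ccc2c(c1)O[C@H](c1cc(OCc9ccccc9)c(OCc9ccccc9)c(OCc9ccccc9)c1)[C@H](OCc9ccccc9)[C@H]2c1c(OCc9ccccc9)ccc2c1[o+]c(-c1cc(OCc9ccccc9)c(OCc9ccccc9)c(OCc9ccccc9)c1)c(OCc9ccccc9)c2-c1c(OCc9ccccc9)cc(OCc9ccccc9)c2c1O[C@H](c1ccc(OCc9ccccc9)c(OCc9ccccc9)c1)[C@H](OCc9ccccc9)C2.CC(C)c1cc(C(C)C)c(-c2cc3ccccc3c3c2OP(=O)([O-])Oc2c(-c4c(C(C)C)cc(C(C)C)cc4C(C)C)cc4ccccc4c2-3)c(C(C)C)c1 | intermediate (not isolated)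

25 | (2R)-3,7-bis(benzyloxy)-4-Lw-8-U-2-[3,4,5-tris(benzyloxy)phenyl]-2H-chromene | C(c9ccccc9)Oc1ccc2c(c1)O[C@H](c1cc(OCc9ccccc9)c(OCc9ccccc9)c(OCc9ccccc9)c1)[C@H](OCc9ccccc9)[C@H]2c1c(OCc9ccccc9)ccc2c1O[C@H](c1cc(OCc9ccccc9)c(OCc9ccccc9)c(OCc9ccccc9)c1)C(OCc9ccccc9)=C2c1c(OCc9ccccc9)cc(OCc9ccccc9)c2c1O[C@H](c1ccc(OCc9ccccc9)c(OCc9ccccc9)c1)[C@H](OCc9ccccc9)C2 | intermediate (not isolated)

26 | pentadeca-O-benzyl ether of the target, (2R,3R,4S)-3,7-bis(benzyloxy)-4-Lw-8-U-2-[3,4,5-tris(benzyloxy)phenyl]chroman (middle ring all-cis) | C(c9ccccc9)Oc1ccc2c(c1)O[C@H](c1cc(OCc9ccccc9)c(OCc9ccccc9)c(OCc9ccccc9)c1)[C@H](OCc9ccccc9)[C@H]2c1c(OCc9ccccc9)ccc2c1O[C@H](c1cc(OCc9ccccc9)c(OCc9ccccc9)c(OCc9ccccc9)c1)[C@H](OCc9ccccc9)[C@@H]2c1c(OCc9ccccc9)cc(OCc9ccccc9)c2c1O[C@H](c1ccc(OCc9ccccc9)c(OCc9ccccc9)c1)[C@H](OCc9ccccc9)C2 | intermediate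

27 | epirobinetinidol-(4β→8)-epirobinetinidol-(4α→8)-epicatechin (CNP0115797.2) | Oc1ccc2c(c1)O[C@H](c1cc(O)c(O)c(O)c1)[C@H](O)[C@H]2c1c(O)ccc2c1O[C@H](c1cc(O)c(O)c(O)c1)[C@H](O)[C@@H]2c1c(O)cc(O)c2c1O[C@H](c1ccc(O)c(O)c1)[C@H](O)C2 | target

## Step count and risks

Total step count: 18. Longest linear sequence: 14 steps (steps 1–6, 8–12, 16–18).

**Step 17.** What may go wrong: the chiral anion may give poor face selection in the first hydride transfer, or hydride may scramble between flavene molecules. The fallback sets out from 13 and comes back at 25; it sets C2 by known chemistry before the aryl addition. The phenol of 13 is masked (NaH, MOMCl) as the MOM ether F1. Claisen–Schmidt condensation with 14 gives the MOM‑protected (E)‑chalcone F2. Juliá–Colonna epoxidation (poly‑L‑leucine, urea–H2O2, DBU) gives the (αR,βS)‑epoxide F3. HCl/MeOH removes the MOM group and the phenol opens the epoxide at the benzylic carbon with inversion, giving the (2R,3R)‑dihydroflavonol F4. BnBr/Ag2O gives its 3‑O‑benzyl ether F5. The cerium reagent made from 22 and CeCl3 adds to C4 to give the tertiary carbinol F6. CSA in toluene eliminates water across C3–C4 to give 25 (C3 is erased). The TFA/nBu3SnH half of step 17 then carries 25 to 26 under control of C2.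

**Step 16.** What may go wrong: the hindered aryllithium may transfer an electron or fail to add to the vinylogous ester carbonyl. The fallback sets out from 17 and comes back at 24; it reverses the polarity. 19 is benzylated (NaH, BnBr) to penta‑O‑benzylepicatechin F7. 17 is activated with Tf2O (2,6‑di‑tert‑butylpyridine, CH2Cl2) to its 4‑triflyloxychromenylium ion. F7 attacks this ion through C8 in an addition–elimination (the classical condensation of flavones with phenol ethers to 4‑arylflavylium salts) and gives the flavylium triflate F8. Exchange of triflate for the sodium salt of the chiral phosphate gives ion pair 24.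

**Step 9.** What may go wrong: the sulfonylation may not distinguish the two phenols, which would scramble the later ring closure. The fallback sets out from 8 and comes back at 13; it replaces the surplus oxygen by a bromine blocking group. 8 is coupled (BF3·OEt2) with 1‑[4‑(benzyloxy)‑5‑bromo‑2‑hydroxyphenyl]ethanone F9 (from commercial 5‑bromo‑2,4‑dihydroxyacetophenone, BnBr, K2CO3), whose only activated free carbon lies between the two oxygens. This gives the bromo ketone F10. The Pd/formate conditions of step 10 then remove the bromine and give 13.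

## Further compounds

F1 | step 17 | 1-[4-(benzyloxy)-2-(methoxymethoxy)-3-U-phenyl]ethanone | C(c9ccccc9)Oc1ccc2c(c1)O[C@H](c1cc(OCc9ccccc9)c(OCc9ccccc9)c(OCc9ccccc9)c1)[C@H](OCc9ccccc9)[C@H]2c1c(OCOC)c(C(C)=O)ccc1OCc9ccccc9

F2 | step 17 | (E)-1-[4-(benzyloxy)-2-(methoxymethoxy)-3-U-phenyl]-3-[3,4,5-tris(benzyloxy)phenyl]prop-2-en-1-one | C(c9ccccc9)Oc1ccc2c(c1)O[C@H](c1cc(OCc9ccccc9)c(OCc9ccccc9)c(OCc9ccccc9)c1)[C@H](OCc9ccccc9)[C@H]2c1c(OCOC)c(C(=O)/C=C/c3cc(OCc9ccccc9)c(OCc9ccccc9)c(OCc9ccccc9)c3)ccc1OCc9ccccc9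

F3 | step 17 | (αR,βS)-epoxide of F2, [4-(benzyloxy)-2-(methoxymethoxy)-3-U-phenyl]{(2R,3S)-3-[3,4,5-tris(benzyloxy)phenyl]oxiran-2-yl}methanone | C(c9ccccc9)Oc1ccc2c(c1)O[C@H](c1cc(OCc9ccccc9)c(OCc9ccccc9)c(OCc9ccccc9)c1)[C@H](OCc9ccccc9)[C@H]2c1c(OCOC)c(C(=O)[C@@H]3O[C@H]3c3cc(OCc9ccccc9)c(OCc9ccccc9)c(OCc9ccccc9)c3)ccc1OCc9ccccc9

F4 | step 17 | (2R,3R)-7-(benzyloxy)-3-hydroxy-8-U-2-[3,4,5-tris(benzyloxy)phenyl]chroman-4-one (2,3-trans) | C(c9ccccc9)Oc1ccc2c(c1)O[C@H](c1cc(OCc9ccccc9)c(OCc9ccccc9)c(OCc9ccccc9)c1)[C@H](OCc9ccccc9)[C@H]2c1c(OCc9ccccc9)ccc2c1O[C@H](c1cc(OCc9ccccc9)c(OCc9ccccc9)c(OCc9ccccc9)c1)[C@@H](O)C2=O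

F5 | step 17 | (2R,3R)-3,7-bis(benzyloxy)-8-U-2-[3,4,5-tris(benzyloxy)phenyl]chroman-4-one | C(c9ccccc9)Oc1ccc2c(c1)O[C@H](c1cc(OCc9ccccc9)c(OCc9ccccc9)c(OCc9ccccc9)c1)[C@H](OCc9ccccc9)[C@H]2c1c(OCc9ccccc9)ccc2c1O[C@H](c1cc(OCc9ccccc9)c(OCc9ccccc9)c(OCc9ccccc9)c1)[C@@H](OCc9ccccc9)C2=O

F6 | step 17 | (2R,3R)-3,7-bis(benzyloxy)-4-Lw-8-U-2-[3,4,5-tris(benzyloxy)phenyl]chroman-4-ol (both C4 epimers) | C(c9ccccc9)Oc1ccc2c(c1)O[C@H](c1cc(OCc9ccccc9)c(OCc9ccccc9)c(OCc9ccccc9)c1)[C@H](OCc9ccccc9)[C@H]2c1c(OCc9ccccc9)ccc2c1O[C@H](c1cc(OCc9ccccc9)c(OCc9ccccc9)c(OCc9ccccc9)c1)[C@@H](OCc9ccccc9)C2(O)c1c(OCc9ccccc9)cc(OCc9ccccc9)c2c1O[C@H](c1ccc(OCc9ccccc9)c(OCc9ccccc9)c1)[C@H](OCc9ccccc9)C2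

F7 | step 16 | 3,5,7,3',4'-penta-O-benzylepicatechin | C(c9ccccc9)Oc1cc(OCc9ccccc9)c2c(c1)O[C@H](c1ccc(OCc9ccccc9)c(OCc9ccccc9)c1)[C@H](OCc9ccccc9)C2

F8 | step 16 | 3,7-bis(benzyloxy)-4-Lw-8-U-2-[3,4,5-tris(benzyloxy)phenyl]chromenylium trifluoromethanesulfonate | C(c9ccccc9)Oc1ccc2c(c1)O[C@H](c1cc(OCc9ccccc9)c(OCc9ccccc9)c(OCc9ccccc9)c1)[C@H](OCc9ccccc9)[C@H]2c1c(OCc9ccccc9)ccc2c1[o+]c(-c1cc(OCc9ccccc9)c(OCc9ccccc9)c(OCc9ccccc9)c1)c(OCc9ccccc9)c2-c1c(OCc9ccccc9)cc(OCc9ccccc9)c2c1O[C@H](c1ccc(OCc9ccccc9)c(OCc9ccccc9)c1)[C@H](OCc9ccccc9)C2.[O-]S(=O)(=O)C(F)(F)F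

F9 | step 9 | 1-[4-(benzyloxy)-5-bromo-2-hydroxyphenyl]ethanone | CC(=O)c1cc(Br)c(OCc2ccccc2)cc1O

F10 | step 9 | 1-[4-(benzyloxy)-5-bromo-2-hydroxy-3-U-phenyl]ethanone | C(c9ccccc9)Oc1ccc2c(c1)O[C@H](c1cc(OCc9ccccc9)c(OCc9ccccc9)c(OCc9ccccc9)c1)[C@H](OCc9ccccc9)[C@H]2c1c(O)c(C(C)=O)cc(Br)c1OCc9ccccc9
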